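The trap in this flask was to time the catalyst by its slowest step, the release of target from catalyst intermediate C, and to take that for the pace of the whole round.

    substrate + target → side product (k1 = 1.5 M⁻¹ s⁻¹)
    2 catalyst intermediate A ⇌ resting dimer, settled at all times (K2 = 25000 M⁻¹)
    reagent + catalyst intermediate A → catalyst intermediate B (k3 = 3000 M⁻¹ s⁻¹)
    catalyst intermediate C → free catalyst + target (k4 = 33 s⁻¹)
    catalyst intermediate B ⇌ released group + catalyst intermediate C (K5 = 0.052 M, k5 = 50 s⁻¹)
    substrate + free catalyst → catalyst intermediate A (k6 = 15000 M⁻¹ s⁻¹)

| setting | north | east | north-west | south-west |
|---|---|---|---|---|
| substrate | 10 mM | 10 mM | 10 mM (fed, over 3.20 min) | 10 mM |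
| reagent | 15.0 mM | 15.0 mM | 15.0 mM | 15.0 mM |
| free catalyst | 20 µM | 20 µM | 20 µM | 20 µM |
| remark | one stirred flow tank at steady state, fed with the mixture as stated, mean residence time 4.0 min | a tube with plug flow, the mixed feed as stated, residence time 4.0 min | a stirred flask in which substrate is dosed at a steady rate over 3.20 min without added volume, worked up at 4.0 min | everything together in a closed stirred flask, run for 4.0 min |
| time |  | 4.0 min | 4.0 min | 4.0 min |

- in percentages every species weighs as the substrate in it: one resting dimer or side product counts as two
- a step written with two of one species runs at k times the square of its concentration and takes two of it each time
- the stated concentrations are those of everything mixed, before any reaction; amounts are the same in each set-up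
- the feed brings no volume worth counting
- run time (east): 4.0 min

- the set-up with the highest amount of target at the outlet or at the end, in percent of the substrate put in ("none" if the first two lie within 2 percentage points) (north / east / north-west / south-west / none)
- amount of target at the outlet or at the end, in percent of the substrate put in, north
- amount of target at the outlet or at the end, in percent of the substrate put in, east
- amount of target at the outlet or at the end, in percent of the substrate put in, north-west
- amount of target at the outlet or at the end, in percent of the substrate put in, south-west

I counted turns. Each substrate costs the catalyst one turn, so the charge needs 500 turns. My first clock gave each turn the time of the slowest step, so it finished in 15.2 s. My second clock added the steps the catalyst passes in a row, with [reagent] held at its charge and the return of step 5 left out. That made a round of 0.0725 s, and capture of substrate is shorter at the start. Multiplied by the turns, this gave the run-through time 36.3 s, the time the catalyst needs at full speed to work through the charge.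

The two clocks parted, and the first one cheated. One catalyst cannot stand in two steps at once, and the other steps together take 0.0422 s, longer than the slowest. These times lie close together, so I called none of them the rate-limiting step.

The run-through time gives the loss. With everything mixed at once, target and substrate share the flask during the run-through, which is shorter than the time allowed. Averaged over the target made, and with side product counted double, the lost share is k1·[substrate]·run/3. That gave 81.9 % for east and 81.9 % for south-west, whereas the slowest-step clock would have given 92.4 %.

In north-west the feed lasts longer than the run-through, so the spare time, shared over the turns, is the wait for substrate, 1/(k6[substrate]). That put [substrate] near 0.214 mM, and the lost share k1[substrate]·tf gave 93.8 %. In north I did the same with the residence time and with [reagent] near 5.00 mM, which gave [substrate] near 0.184 mM and 88.3 %. My order was north-west first.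

The forecast gave 86.4 % for north, 77 % for east, 93.2 % for north-west and 77 % for south-west, with north-west best, saying “Slow dosing keeps substrate lowest throughout”.

The simulation gave 87.6 %, 79.2 %, 93.9 % and 79.2 % in that order, with north-west best.

In east, half of the turnover of the turning of reagent and catalyst intermediate A into catalyst intermediate B was done by 0.353 min. Times 2, that reads 42.4 s, nearer my 36.3 s than the 15.2 s of my first clock. A part of the lead of north-west came from the slow dosing of substrate: with the dosing taken away, north-west fell from 93.9 % to 79.2 %.

On the east flask with 17 mM of substrate, the run-through grows to 61.6 s and the same reckoning gives 47.6 %. The simulation gave 56.3 %, somewhat higher, with side product at 43.7 %.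

(The numbers are assumed.)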